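**Plan**

- Retrosynthesis: the acid goes back to a CH2OSiMe2t-Bu group and the 7-OMe to a 7-OSi(i-Pr)3 group. The benzene ring is then cut at C4a–C5, C5–C6, C7–C8 and C8–C8a, giving an α-diazoketone on a chiral dihydropyranone and a chiral siloxyalkyne.
- Enabling feature: the hexasubstituted ring C4a–C5–C6–C7–C8–C8a carries O at C5, C7 and C8a and C at C4a, C6 and C8. A vinylketene (C5, C8, C8a=C4a, the last two already the ring double bond of the pyranone O1–C2–C3–C4–C4a–C8a) and an ynol ether (C6≡C7–O) deliver exactly this order.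
- Forward: the dihydropyranone ring is closed first by 6-endo cyclisation of a β-hydroxy ynone. The benzene ring is then built onto it in one operation (Wolff shift, [2+2], 4π opening, 6π closure).
- Stereochemistry: C2 (S) and C3 (R), cis, come from an Evans syn aldol of the (R)-benzyl propionyl imide with acetaldehyde. The side-chain centre (R) comes from an Evans allylation of the (S)-benzyl heptanoyl imide.
- Endgame: buffered fluoride, base-free methylation of the non-chelated 7-OH and a two-stage neutral or weakly acidic oxidation, so the base-labile cis C2/C3 pair is never exposed.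

Key step: step 16

Remark: the labels O1, C2, C3, C4, C4a, C5–C8, C8a are those of the chroman-4-one of the target and are used for the same atoms in its precursors. The carbinol carbon made in step 2 is carried in both configurations because step 9 erases it.

**Step 1**
Reactants: 1 2-methylbut-3-en-2-ol
Product: 3 5-methylhex-4-enal, via allyl vinyl ether 2 (not isolated)
Conditions: ethyl vinyl ether (excess), H3PO4 (cat.), sealed vessel, 150 °C
Reagents that add atoms: ethyl vinyl ether C=COCC
Why: acid-catalysed vinyl ether exchange gives 2, whose Claisen rearrangement ([3,3]-sigmatropic shift) moves the double bond into the trisubstituted position and delivers the γ,δ-unsaturated aldehyde.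

**Step 2**
Reactants: 3 5-methylhex-4-enal
Product: 4 7-methyloct-6-en-1-yn-3-ol (racemic)
Conditions: HC≡CMgBr, THF, 0 °C
Reagents that add atoms: ethynylmagnesium bromide C#C[Mg]Br
Why: Grignard 1,2-addition of an acetylide to an unhindered aldehyde, with the new carbinol centre left racemic because it later becomes a ketone.

**Step 3**
Reactants: 4 7-methyloct-6-en-1-yn-3-ol
Product: 5 tert-butyl(dimethyl)[(7-methyloct-6-en-1-yn-3-yl)oxy]silane (racemic)
Conditions: t-BuMe2SiCl, imidazole, DMF, rt
Reagents that add atoms: tert-butyldimethylsilyl chloride CC(C)(C)[Si](C)(C)Cl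
Why: imidazole-promoted silylation of a secondary alcohol, so that only the alkyne C–H is deprotonated in step 6.

**Step 4**
Reactants: 6 (R)-4-benzyl-3-propionyloxazolidin-2-one; 7 acetaldehyde
Product: 9 (R)-4-benzyl-3-[(2R,3S)-3-hydroxy-2-methylbutanoyl]oxazolidin-2-one, via boron enolate 8 (not isolated)
Conditions: Bu2BOTf, Et3N, CH2Cl2, −78 to 0 °C; then MeOH, pH 7 buffer, H2O2, 0 °C
Reagents that add atoms: none
Why: Evans syn aldol, in which Z-boron enolate 8 reacts through a chair transition state on the face away from the benzyl group, so the (R)-auxiliary sets (2R,3S), the later C3 (R) and C2 (S).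

**Step 5**
Reactants: 9 (R)-4-benzyl-3-[(2R,3S)-3-hydroxy-2-methylbutanoyl]oxazolidin-2-one
Product: 10 (2R,3S)-3-hydroxy-N-methoxy-N,2-dimethylbutanamide
Conditions: MeNH(OMe)·HCl, AlMe3, THF, 0 °C to rt
Reagents that add atoms: N,O-dimethylhydroxylamine hydrochloride CNOC.Cl
Why: aluminium amide transamidation (Weinreb amide formation) attacks the exocyclic imide carbonyl, is helped by the free β-hydroxyl group and leaves both stereocentres untouched.

**Step 6**
Reactants: 10 (2R,3S)-3-hydroxy-N-methoxy-N,2-dimethylbutanamide; 5 tert-butyl(dimethyl)[(7-methyloct-6-en-1-yn-3-yl)oxy]silane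
Product: 12 (2S,3R,7RS)-7-(tert-butyldimethylsilyloxy)-2-hydroxy-3,11-dimethyldodec-10-en-5-yn-4-one, via lithium acetylide 11 (not isolated)
Conditions: 5 (2.2 equiv), n-BuLi (2.1 equiv), THF, −78 °C; then 10, −78 to −20 °C; aqueous quench
Reagents that add atoms: none
Why: acetylide addition to a Weinreb amide stops at the chelated tetrahedral adduct and gives the ynone on quench, the first equivalent of 11 only deprotonating the hydroxyl group and returning 5.

**Step 7**
Reactants: 12 (2S,3R,7RS)-7-(tert-butyldimethylsilyloxy)-2-hydroxy-3,11-dimethyldodec-10-en-5-yn-4-one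
Product: 13 (2S,3R)-6-[(1RS)-1-(tert-butyldimethylsilyloxy)-5-methylhex-4-enyl]-2,3-dimethyl-2,3-dihydro-4H-pyran-4-one
Conditions: AgOTf (10 mol %), CH2Cl2, rt, dark
Reagents that add atoms: none
Why: π-acid-catalysed 6-endo-dig oxa-Michael cyclisation of a β-hydroxy ynone, in which the oxygen adds to the alkyne carbon β to the ketone, the C2–O bond stays intact and the neutral medium spares C3.

**Step 8**
Reactants: 13 (2S,3R)-6-[(1RS)-1-(tert-butyldimethylsilyloxy)-5-methylhex-4-enyl]-2,3-dimethyl-2,3-dihydro-4H-pyran-4-one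
Product: 14 (2S,3R)-6-[(1RS)-1-hydroxy-5-methylhex-4-enyl]-2,3-dimethyl-2,3-dihydro-4H-pyran-4-one
Conditions: HF·pyridine, THF, 0 °C to rt
Reagents that add atoms: none
Why: fluoride cleavage of a silyl ether in a weakly acidic medium, preferred to Bu4NF so that C3–H next to the vinylogous ester meets no base.

**Step 9**
Reactants: 14 (2S,3R)-6-[(1RS)-1-hydroxy-5-methylhex-4-enyl]-2,3-dimethyl-2,3-dihydro-4H-pyran-4-one
Product: 15 (2S,3R)-2,3-dimethyl-6-(5-methylhex-4-enoyl)-2,3-dihydro-4H-pyran-4-one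
Conditions: Dess–Martin periodinane, CH2Cl2, 0 °C to rt
Reagents that add atoms: none
Why: Dess–Martin oxidation of a secondary allylic-type alcohol under neutral conditions removes the stereorandom carbinol centre and leaves the trisubstituted alkene and the cis-dimethyl pair alone.

**Step 10**
Reactants: 15 (2S,3R)-2,3-dimethyl-6-(5-methylhex-4-enoyl)-2,3-dihydro-4H-pyran-4-one
Product: 18 (2S,3R)-6-(2-diazo-5-methylhex-4-enoyl)-2,3-dimethyl-2,3-dihydro-4H-pyran-4-one, via lithium enolate 16 (not isolated), via trifluoroacetyl diketone 17 (not isolated)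
Conditions: LiN(SiMe3)2 (1.05 equiv), THF, −78 °C; CF3CO2CH2CF3; dilute HCl wash; then MsN3, Et3N, H2O (1 equiv), MeCN, rt
Reagents that add atoms: methanesulfonyl azide CS(=O)(=O)N=[N+]=[N-]; 2,2,2-trifluoroethyl trifluoroacetate FC(F)(F)COC(=O)C(F)(F)F (its atoms stay only in 17)
Why: detrifluoroacetylative diazo transfer (a Regitz-type reaction), in which kinetic deprotonation takes the secondary CH2 of the more acidic side-chain ketone rather than the tertiary C3–H, trifluoroacetylation activates that carbon and mesyl azide transfers N2 with loss of the trifluoroacetyl group.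

**Step 11**
Reactants: 19 (S)-4-benzyloxazolidin-2-one; 20 heptanoyl chloride
Product: 21 (S)-4-benzyl-3-heptanoyloxazolidin-2-one
Conditions: Et3N, DMAP (cat.), CH2Cl2, 0 °C to rt
Reagents that add atoms: none
Why: DMAP-catalysed N-acylation of an oxazolidinone with an acid chloride.

**Step 12**
Reactants: 21 (S)-4-benzyl-3-heptanoyloxazolidin-2-one
Product: 23 (S)-4-benzyl-3-[(R)-2-pentylpent-4-enoyl]oxazolidin-2-one, via sodium enolate 22 (not isolated)
Conditions: NaN(SiMe3)2, THF, −78 °C; allyl iodide, −78 to −40 °C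
Reagents that add atoms: allyl iodide C=CCI
Why: Evans asymmetric alkylation, in which the chelated Z-enolate 22 is allylated on the face opposite the benzyl group, so the (S)-auxiliary gives the (R) centre that becomes the benzylic carbon of the side chain.

**Step 13**
Reactants: 23 (S)-4-benzyl-3-[(R)-2-pentylpent-4-enoyl]oxazolidin-2-one
Product: 26 (R)-3-pentyldihydrofuran-2(3H)-one, via aldehyde 24 (not isolated), via hydroxy imide 25 (not isolated)
Conditions: O3, CH2Cl2–MeOH, −78 °C; Me2S; then NaBH4, 0 °C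
Reagents that add atoms: ozone [O-][O+]=O
Why: ozonolysis with reductive work-up shortens the allyl group to aldehyde 24, borohydride reduction gives 25, and its alkoxide attacks the imide carbonyl (5-exo-trig lactonisation) and expels the auxiliary without touching the α-centre.

**Step 14**
Reactants: 26 (R)-3-pentyldihydrofuran-2(3H)-one
Product: 29 ethyl (R)-2-[2-(tert-butyldimethylsilyloxy)ethyl]heptanoate, via potassium carboxylate 27 (not isolated), via hydroxy ester 28 (not isolated)
Conditions: KOH (1.0 equiv), EtOH–H2O, rt; evaporate; EtI, DMF, rt; then imidazole, t-BuMe2SiCl, rt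
Reagents that add atoms: potassium hydroxide [K+].[OH-]; iodoethane CCI; tert-butyldimethylsilyl chloride CC(C)(C)[Si](C)(C)Cl
Why: saponification, SN2 O-alkylation of the carboxylate and silylation are run in one flask so that γ-hydroxy ester 28 is capped before it can close back to the lactone, the carboxylate stage shielding the α-centre from enolisation.

**Step 15**
Reactants: 29 ethyl (R)-2-[2-(tert-butyldimethylsilyloxy)ethyl]heptanoate
Product: 31 (R)-tert-butyldimethyl({3-[(triisopropylsilyloxy)ethynyl]octyl}oxy)silane, via lithium ynolate 30 (not isolated)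
Conditions: CH2Br2, lithium 2,2,6,6-tetramethylpiperidide, THF, −78 °C; n-BuLi, −78 to 0 °C; i-Pr3SiCl, −78 to 0 °C
Reagents that add atoms: dibromomethane BrCBr; triisopropylsilyl chloride CC(C)[Si](Cl)(C(C)C)C(C)C
Why: Kowalski ester homologation stopped at the ynolate, in which LiCHBr2 adds to the ester, Br/Li exchange on the dibromo enolate triggers a 1,2-shift of the secondary alkyl group with retention, and the bulky silyl chloride traps ynolate 30 on oxygen.

**Step 16**
Reactants: 18 (2S,3R)-6-(2-diazo-5-methylhex-4-enoyl)-2,3-dimethyl-2,3-dihydro-4H-pyran-4-one; 31 (R)-tert-butyldimethyl({3-[(triisopropylsilyloxy)ethynyl]octyl}oxy)silane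
Product: 36 (2S,3R)-6-[(R)-1-(tert-butyldimethylsilyloxy)octan-3-yl]-5-hydroxy-2,3-dimethyl-8-(3-methylbut-2-enyl)-7-(triisopropylsilyloxy)chroman-4-one, via ketene 32 (not isolated), via cyclobutenone 33 (not isolated), via dienylketene 34 (not isolated), via cyclohexadienone 35 (not isolated)
Conditions: 31 (1.5 equiv), degassed ClCH2CH2Cl, hν (LED, 400–450 nm), 15 °C; then 80 °C
Reagents that add atoms: none
Why: Proposed new method: light expels N2 from 18 and the sp2 carbon C8a shifts from the carbonyl carbon to the diazo carbon C8 (Wolff rearrangement, new bond C8–C8a) to give ketene 32, which the ynol ether takes up in a [2+2] cycloaddition (nucleophilic C6 to the ketene carbon C5, C7 to C8) to give cyclobutenone 33. On warming, 33 opens in a four-electron conrotatory process (C5–C8 breaks) to dienylketene 34, and the benzene ring, the only ring closed here, forms by six-electron disrotatory electrocyclisation of C5 onto C4a, after which cyclohexadienone 35 tautomerises to the phenol hydrogen-bonded to C4=O. The closest known reaction type is the Danheiser benzannulation in its diazoketone form, shown for diazomethyl ketones of cycloalkenes, arenes and furans with triisopropylsiloxyalkynes, among them alkynes with a stereocentre next to the triple bond; not shown so far are a dihydropyranone (a β-alkoxy enone) as the vinyl part and an alkyl group on the diazo carbon. No stereocentre of 36 is made here, since the quaternary carbon of 33 and the C4a–H carbon of 35 become planar again, and C2, C3 and the side-chain centre meet neither acid nor base. Regioselectivity is needed in the [2+2] step and is secured by polarity: the carbon β to the siloxy group is the nucleophile and the ketene carbonyl carbon the electrophile, so the siloxy carbon ends as C7 and the ketene oxygen as 5-OH. Chemoselectivity is needed at the carbene stage, where the Wolff shift must be faster than the 1,2-hydride shift from the allylic CH2, and at the absorption stage, where the enone should stay unexcited; direct long-wavelength irradiation of the singlet diazoketone, the good migrating ability of an sp2 carbon and an excess of 31 are meant to secure both.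

**Step 17**
Reactants: 36 (2S,3R)-6-[(R)-1-(tert-butyldimethylsilyloxy)octan-3-yl]-5-hydroxy-2,3-dimethyl-8-(3-methylbut-2-enyl)-7-(triisopropylsilyloxy)chroman-4-one
Product: 37 (2S,3R)-5,7-dihydroxy-6-[(R)-1-hydroxyoctan-3-yl]-2,3-dimethyl-8-(3-methylbut-2-enyl)chroman-4-one
Conditions: Bu4NF, AcOH (1:1, 3 equiv each), THF, 0 °C to rt
Reagents that add atoms: none
Why: fluoride cleavage of the aryl and the alkyl silyl ether, with acetic acid buffering the phenoxide so that neither retro-oxa-Michael opening nor enolisation can scramble the cis C2/C3 pair.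

**Step 18**
Reactants: 37 (2S,3R)-5,7-dihydroxy-6-[(R)-1-hydroxyoctan-3-yl]-2,3-dimethyl-8-(3-methylbut-2-enyl)chroman-4-one
Product: 38 (2S,3R)-5-hydroxy-6-[(R)-1-hydroxyoctan-3-yl]-7-methoxy-2,3-dimethyl-8-(3-methylbut-2-enyl)chroman-4-one
Conditions: Me3SiCHN2, toluene–MeOH, 0 °C to rt
Reagents that add atoms: trimethylsilyldiazomethane C[Si](C)(C)C=[N+]=[N-]
Why: O-methylation by a diazoalkane needs a proton donor, which only the vinylogous-acid 7-OH is, since the 5-OH is held in the hydrogen bond to C4=O, the aliphatic alcohol is far too weak an acid and no base is present.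

**Step 19**
Reactants: 38 (2S,3R)-5-hydroxy-6-[(R)-1-hydroxyoctan-3-yl]-7-methoxy-2,3-dimethyl-8-(3-methylbut-2-enyl)chroman-4-one
Product: 39 (R)-3-[(2S,3R)-5-hydroxy-7-methoxy-2,3-dimethyl-8-(3-methylbut-2-enyl)-4-oxochroman-6-yl]octanal
Conditions: Dess–Martin periodinane (1.1 equiv), CH2Cl2, 0 °C
Reagents that add atoms: none
Why: Dess–Martin oxidation of a primary alcohol to the aldehyde under neutral conditions, the chelated phenol on a fully substituted ring and the prenyl group being left alone when only a slight excess is used.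

**Step 20**
Reactants: 39 (R)-3-[(2S,3R)-5-hydroxy-7-methoxy-2,3-dimethyl-8-(3-methylbut-2-enyl)-4-oxochroman-6-yl]octanal
Product: 40 (R)-3-[(2S,3R)-5-hydroxy-7-methoxy-2,3-dimethyl-8-(3-methylbut-2-enyl)-4-oxochroman-6-yl]octanoic acid
Conditions: NaClO2, NaH2PO4, 2-methylbut-2-ene (large excess), t-BuOH–H2O, 0 °C to rt
Reagents that add atoms: sodium chlorite [Na+].[O-]Cl=O
Why: Pinnick oxidation of the aldehyde in a weakly acidic buffer, with 2-methylbut-2-ene taking up the hypochlorous acid so that the prenyl group and the electron-rich ring are not chlorinated.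

**Compound list**

1 | 2-methylbut-3-en-2-ol | CC(C)(O)C=C | starting material
2 | 3-methyl-3-(vinyloxy)but-1-ene | C=COC(C)(C)C=C | intermediate
3 | 5-methylhex-4-enal | CC(C)=CCCC=O | intermediate
4 | 7-methyloct-6-en-1-yn-3-ol (racemic) | CC(C)=CCCC(O)C#C | intermediate
5 | tert-butyl(dimethyl)[(7-methyloct-6-en-1-yn-3-yl)oxy]silane (racemic) | CC(C)=CCCC(O[Si](C)(C)C(C)(C)C)C#C | intermediate
6 | (R)-4-benzyl-3-propionyloxazolidin-2-one | CCC(=O)N1[C@H](Cc2ccccc2)COC1=O | starting material
7 | acetaldehyde | CC=O | starting material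
8 | Z-dibutylboron enolate of 6 | C/C=C(\OB(CCCC)CCCC)N1[C@H](Cc2ccccc2)COC1=O | intermediate
9 | (R)-4-benzyl-3-[(2R,3S)-3-hydroxy-2-methylbutanoyl]oxazolidin-2-one | O[C@@H](C)[C@@H](C)C(=O)N1[C@H](Cc2ccccc2)COC1=O | intermediate
10 | (2R,3S)-3-hydroxy-N-methoxy-N,2-dimethylbutanamide | O[C@@H](C)[C@@H](C)C(=O)N(C)OC | intermediate
11 | lithium acetylide of 5 | CC(C)=CCCC(O[Si](C)(C)C(C)(C)C)C#C[Li] | intermediate
12 | (2S,3R,7RS)-7-(tert-butyldimethylsilyloxy)-2-hydroxy-3,11-dimethyldodec-10-en-5-yn-4-one | O[C@@H](C)[C@@H](C)C(=O)C#CC(CCC=C(C)C)O[Si](C)(C)C(C)(C)C | intermediate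
13 | (2S,3R)-6-[(1RS)-1-(tert-butyldimethylsilyloxy)-5-methylhex-4-enyl]-2,3-dimethyl-2,3-dihydro-4H-pyran-4-one | C1=C(C(CCC=C(C)C)O[Si](C)(C)C(C)(C)C)O[C@@H](C)[C@@H](C)C1=O | intermediate
14 | (2S,3R)-6-[(1RS)-1-hydroxy-5-methylhex-4-enyl]-2,3-dimethyl-2,3-dihydro-4H-pyran-4-one | C1=C(C(O)CCC=C(C)C)O[C@@H](C)[C@@H](C)C1=O | intermediate
15 | (2S,3R)-2,3-dimethyl-6-(5-methylhex-4-enoyl)-2,3-dihydro-4H-pyran-4-one | C1=C(C(=O)CCC=C(C)C)O[C@@H](C)[C@@H](C)C1=O | intermediate
16 | lithium enolate of 15 (side-chain ketone) | C1=C(C(O[Li])=CCC=C(C)C)O[C@@H](C)[C@@H](C)C1=O | intermediate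
17 | 1-[(2S,3R)-2,3-dimethyl-4-oxo-3,4-dihydro-2H-pyran-6-yl]-4,4,4-trifluoro-2-(3-methylbut-2-enyl)butane-1,3-dione | C1=C(C(=O)C(CC=C(C)C)C(=O)C(F)(F)F)O[C@@H](C)[C@@H](C)C1=O | intermediate
18 | (2S,3R)-6-(2-diazo-5-methylhex-4-enoyl)-2,3-dimethyl-2,3-dihydro-4H-pyran-4-one | C1=C(C(=O)C(=[N+]=[N-])CC=C(C)C)O[C@@H](C)[C@@H](C)C1=O | intermediate
19 | (S)-4-benzyloxazolidin-2-one | O=C1N[C@@H](Cc2ccccc2)CO1 | starting material
20 | heptanoyl chloride | CCCCCCC(=O)Cl | starting material
21 | (S)-4-benzyl-3-heptanoyloxazolidin-2-one | CCCCCCC(=O)N1[C@@H](Cc2ccccc2)COC1=O | intermediate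
22 | Z-sodium enolate of 21 | CCCCC/C=C(\[O-])N1[C@@H](Cc2ccccc2)COC1=O.[Na+] | intermediate
23 | (S)-4-benzyl-3-[(R)-2-pentylpent-4-enoyl]oxazolidin-2-one | CCCCC[C@H](CC=C)C(=O)N1[C@@H](Cc2ccccc2)COC1=O | intermediate
24 | (R)-3-[(S)-4-benzyl-2-oxooxazolidine-3-carbonyl]octanal | CCCCC[C@H](CC=O)C(=O)N1[C@@H](Cc2ccccc2)COC1=O | intermediate
25 | (S)-4-benzyl-3-[(R)-2-(2-hydroxyethyl)heptanoyl]oxazolidin-2-one | CCCCC[C@H](CCO)C(=O)N1[C@@H](Cc2ccccc2)COC1=O | intermediate
26 | (R)-3-pentyldihydrofuran-2(3H)-one | CCCCC[C@@H]1CCOC1=O | intermediate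
27 | potassium (R)-2-(2-hydroxyethyl)heptanoate | CCCCC[C@H](CCO)C(=O)[O-].[K+] | intermediate
28 | ethyl (R)-2-(2-hydroxyethyl)heptanoate | CCCCC[C@H](CCO)C(=O)OCC | intermediate
29 | ethyl (R)-2-[2-(tert-butyldimethylsilyloxy)ethyl]heptanoate | CCCCC[C@H](CCO[Si](C)(C)C(C)(C)C)C(=O)OCC | intermediate
30 | lithium (R)-3-[2-(tert-butyldimethylsilyloxy)ethyl]oct-1-yn-1-olate | CCCCC[C@H](CCO[Si](C)(C)C(C)(C)C)C#CO[Li] | intermediate
31 | (R)-tert-butyldimethyl({3-[(triisopropylsilyloxy)ethynyl]octyl}oxy)silane | CCCCC[C@H](CCO[Si](C)(C)C(C)(C)C)C#CO[Si](C(C)C)(C(C)C)C(C)C | intermediate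
32 | 2-[(2S,3R)-2,3-dimethyl-4-oxo-3,4-dihydro-2H-pyran-6-yl]-5-methylhexa-1,4-dien-1-one (ketene) | C1=C(C(=C=O)CC=C(C)C)O[C@@H](C)[C@@H](C)C1=O | intermediate
33 | 2-[(R)-1-(tert-butyldimethylsilyloxy)octan-3-yl]-4-[(2S,3R)-2,3-dimethyl-4-oxo-3,4-dihydro-2H-pyran-6-yl]-4-(3-methylbut-2-enyl)-3-(triisopropylsilyloxy)cyclobut-2-enone (both configurations at C4 of the four-membered ring) | CCCCC[C@H](CCO[Si](C)(C)C(C)(C)C)C1=C(O[Si](C(C)C)(C(C)C)C(C)C)C(CC=C(C)C)(C1=O)C2=CC(=O)[C@H](C)[C@H](C)O2 | intermediate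
34 | dienylketene from ring opening of 33 | CCCCC[C@H](CCO[Si](C)(C)C(C)(C)C)C(=C=O)C(O[Si](C(C)C)(C(C)C)C(C)C)=C(CC=C(C)C)C1=CC(=O)[C@H](C)[C@H](C)O1 | intermediate
35 | cyclohexa-2,4-dienone tautomer of 36 (C4a–H) | CCCCC[C@H](CCO[Si](C)(C)C(C)(C)C)C1=C(O[Si](C(C)C)(C(C)C)C(C)C)C(CC=C(C)C)=C2O[C@@H](C)[C@@H](C)C(=O)C2C1=O | intermediate
36 | (2S,3R)-6-[(R)-1-(tert-butyldimethylsilyloxy)octan-3-yl]-5-hydroxy-2,3-dimethyl-8-(3-methylbut-2-enyl)-7-(triisopropylsilyloxy)chroman-4-one | CCCCC[C@H](CCO[Si](C)(C)C(C)(C)C)c1c(O)c2c(c(CC=C(C)C)c1O[Si](C(C)C)(C(C)C)C(C)C)O[C@@H](C)[C@@H](C)C2=O | intermediate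
37 | (2S,3R)-5,7-dihydroxy-6-[(R)-1-hydroxyoctan-3-yl]-2,3-dimethyl-8-(3-methylbut-2-enyl)chroman-4-one | CCCCC[C@H](CCO)c1c(O)c2c(c(CC=C(C)C)c1O)O[C@@H](C)[C@@H](C)C2=O | intermediate
38 | (2S,3R)-5-hydroxy-6-[(R)-1-hydroxyoctan-3-yl]-7-methoxy-2,3-dimethyl-8-(3-methylbut-2-enyl)chroman-4-one | CCCCC[C@H](CCO)c1c(O)c2c(c(CC=C(C)C)c1OC)O[C@@H](C)[C@@H](C)C2=O | intermediate
39 | (R)-3-[(2S,3R)-5-hydroxy-7-methoxy-2,3-dimethyl-8-(3-methylbut-2-enyl)-4-oxochroman-6-yl]octanal | CCCCC[C@H](CC=O)c1c(O)c2c(c(CC=C(C)C)c1OC)O[C@@H](C)[C@@H](C)C2=O | intermediate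
40 | (R)-3-[(2S,3R)-5-hydroxy-7-methoxy-2,3-dimethyl-8-(3-methylbut-2-enyl)-4-oxochroman-6-yl]octanoic acid | CCCCC[C@H](CC(=O)O)c1c(O)c2c(c(CC=C(C)C)c1OC)O[C@@H](C)[C@@H](C)C2=O | target

**Step count**

Total step count: 20.
Longest linear sequence: 13 steps (1, 2, 3, 6, 7, 8, 9, 10, 16, 17, 18, 19, 20).

**Steps most likely to fail**

**1. Step 16.**
- Risk: the carbene-type intermediate may lose its energy by 1,2-hydride shift from the allylic CH2 faster than C8a migrates. The enone chromophore may also absorb and enter photocycloaddition with the alkyne.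
- Fallback: the alkyl group is taken off the diazo carbon and the prenyl group is added after the ring is made. The fallback sets out from 10 and comes back at 36.
- Compound 10 is treated as in step 6 with commercial tert-butyl(but-3-yn-2-yloxy)dimethylsilane, deprotonated with n-BuLi, to give the ynone F1.
- AgOTf closes it to the pyranone silyl ether F2, HF·pyridine frees the alcohol F3, and Dess–Martin periodinane gives the 6-acetylpyranone F4.
- LiN(SiMe3)2 and CF3CO2CH2CF3 give the trifluoroacetyl diketone F5, and MsN3 with Et3N gives the diazomethyl ketone F6.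
- This compound has no hydrogen next to the carbene carbon. It is of the diazomethyl ketone type of a cyclic alkene for which the benzannulation with siloxyalkynes is established.
- Irradiation with 31 followed by heating should give the 8-unsubstituted chromanone F7.
- N-Iodosuccinimide iodinates the only free ring position to give the 8-iodochromanone F8.
- A Stille coupling with Bu3SnCH2CH=CMe2 and Pd(PPh3)4 in DMF then installs the prenyl group and gives 36.

**2. Step 10.**
- Risk: the amide base may also remove C3–H, with epimerisation towards the trans-dimethyl series. The enolate may also add to the doubly activated C4a=C8a bond of a second molecule.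
- Fallback: the α-carbon is activated without any strong base. The fallback sets out from 15 and comes back at 18.
- Heating 15 with Me2NCH(OMe)2 in toluene condenses only at the CH2 group, since the tertiary C3–H cannot form an enaminone, and gives the enaminone F9.
- Tosyl azide in CH2Cl2 adds to its electron-rich double bond. The triazoline then fragments (diazo transfer to an enaminone) to 18 and a sulfonyl formamidine.

**3. Step 15.**
- Risk: incomplete halogen–lithium exchange or rearrangement, deprotonation at the α-centre before the carbenoid adds, or silylation on carbon instead of oxygen.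
- Fallback: the ynolate is made by oxidation of an acetylide instead of by rearrangement. The fallback sets out from 29 and comes back at 30, and so at 31.
- i-Bu2AlH at −78 °C reduces 29 to the aldehyde F10.
- CBr4 and PPh3 (Corey–Fuchs olefination) give the dibromoalkene F11.
- Two equivalents of n-BuLi give the lithium acetylide F12.
- In the same flask, t-BuOOLi (from t-BuOOH and LiN(SiMe3)2) oxidises F12 to ynolate 30, which i-Pr3SiOTf traps as 31.

**Further compounds**

F1 | step 16 | (2S,3R,7RS)-7-(tert-butyldimethylsilyloxy)-2-hydroxy-3-methyloct-5-yn-4-one | O[C@@H](C)[C@@H](C)C(=O)C#CC(C)O[Si](C)(C)C(C)(C)C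
F2 | step 16 | (2S,3R)-6-[(1RS)-1-(tert-butyldimethylsilyloxy)ethyl]-2,3-dimethyl-2,3-dihydro-4H-pyran-4-one | C1=C(C(C)O[Si](C)(C)C(C)(C)C)O[C@@H](C)[C@@H](C)C1=O
F3 | step 16 | (2S,3R)-6-[(1RS)-1-hydroxyethyl]-2,3-dimethyl-2,3-dihydro-4H-pyran-4-one | C1=C(C(C)O)O[C@@H](C)[C@@H](C)C1=O
F4 | step 16 | (2S,3R)-6-acetyl-2,3-dimethyl-2,3-dihydro-4H-pyran-4-one | C1=C(C(C)=O)O[C@@H](C)[C@@H](C)C1=O
F5 | step 16 | 1-[(2S,3R)-2,3-dimethyl-4-oxo-3,4-dihydro-2H-pyran-6-yl]-4,4,4-trifluorobutane-1,3-dione | C1=C(C(=O)CC(=O)C(F)(F)F)O[C@@H](C)[C@@H](C)C1=O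
F6 | step 16 | (2S,3R)-6-(2-diazoacetyl)-2,3-dimethyl-2,3-dihydro-4H-pyran-4-one | C1=C(C(=O)C=[N+]=[N-])O[C@@H](C)[C@@H](C)C1=O
F7 | step 16 | (2S,3R)-6-[(R)-1-(tert-butyldimethylsilyloxy)octan-3-yl]-5-hydroxy-2,3-dimethyl-7-(triisopropylsilyloxy)chroman-4-one | CCCCC[C@H](CCO[Si](C)(C)C(C)(C)C)c1c(O)c2c(cc1O[Si](C(C)C)(C(C)C)C(C)C)O[C@@H](C)[C@@H](C)C2=O
F8 | step 16 | (2S,3R)-6-[(R)-1-(tert-butyldimethylsilyloxy)octan-3-yl]-5-hydroxy-8-iodo-2,3-dimethyl-7-(triisopropylsilyloxy)chroman-4-one | CCCCC[C@H](CCO[Si](C)(C)C(C)(C)C)c1c(O)c2c(c(I)c1O[Si](C(C)C)(C(C)C)C(C)C)O[C@@H](C)[C@@H](C)C2=O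
F9 | step 10 | (2S,3R)-6-[2-(dimethylaminomethylidene)-5-methylhex-4-enoyl]-2,3-dimethyl-2,3-dihydro-4H-pyran-4-one | C1=C(C(=O)C(=CN(C)C)CC=C(C)C)O[C@@H](C)[C@@H](C)C1=O
F10 | step 15 | (R)-2-[2-(tert-butyldimethylsilyloxy)ethyl]heptanal | CCCCC[C@H](CCO[Si](C)(C)C(C)(C)C)C=O
F11 | step 15 | (R)-tert-butyl{[3-(2,2-dibromoethenyl)octyl]oxy}dimethylsilane | CCCCC[C@H](CCO[Si](C)(C)C(C)(C)C)C=C(Br)Br
F12 | step 15 | lithium acetylide of (R)-tert-butyl[(3-ethynyloctyl)oxy]dimethylsilane | CCCCC[C@H](CCO[Si](C)(C)C(C)(C)C)C#C[Li]
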